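The benzylic CH2–C4 bond of the oxolane ring carries the whole plan. In the target this bond is anti to the C3–O bond of the spiro-epoxide, whose CH2 is the second arm on C3. The key step uses both facts: a 3-silyloxy-4-methoxybenzyl Grignard reagent opens a ring-fused 3,4-epoxyoxolane, which carries the C2 aryl group and a chloromethyl group on C3, at C4 with inversion, and the freed C3 alkoxide closes onto the chloromethyl carbon. One operation joins the halves, sets C4 cis to the C2 aryl group and turns the fused epoxide into the spiro-epoxide. The epoxy chloride comes from vanillin and but-2-yne-1,4-diol; a Sharpless epoxidation sets the absolute configuration.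

Key step: step 10

Remark: the oxolane locants of the target (O1, C2 bearing the aryl group, C3, C4 bearing the benzyl group, C5) are kept for every ring intermediate, and the carbon on C3 outside the oxolane ring is called C9.

Step 1
Reactants: 1 vanillin (4-hydroxy-3-methoxybenzaldehyde)
Product: 2 3-methoxy-4-[(triisopropylsilyl)oxy]benzaldehyde
Conditions: TIPSCl, imidazole, DMF, rt
Reagents that add atoms: triisopropylsilyl chloride (TIPSCl), CC(C)[Si](Cl)(C(C)C)C(C)C
Why: Imidazole-promoted O-silylation of the phenol (silyl ether formation) should be clean, and the bulky silyl ether is chosen to survive the organometallic, acidic and oxidative steps and to leave with fluoride at the end.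

Step 2
Reactants: 3 but-2-yne-1,4-diol
Product: 5 (Z)-2-iodobut-2-ene-1,4-diol, via cyclic alkenylaluminate 4 (not isolated)
Conditions: NaAlH2(OCH2CH2OMe)2, THF, 0 °C → rt; then iodine, THF, −78 °C → rt
Reagents that add atoms: iodine, [I][I]
Why: Hydroxyl-directed anti-hydroalumination of the propargylic alcohol, then iodinolysis of the alkenyl–aluminium bond with retention, should give the (Z)-iodide with iodine cis to the distal CH2OH, the geometry needed later to close the oxolane ring.

Step 3
Reactants: 2 3-methoxy-4-[(triisopropylsilyl)oxy]benzaldehyde; 5 (Z)-2-iodobut-2-ene-1,4-diol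
Product: 6 (Z)-2-{hydroxy[3-methoxy-4-(triisopropylsilyloxy)phenyl]methyl}but-2-ene-1,4-diol (racemic)
Conditions: CrCl2 (4 equiv), NiCl2 (2 mol%), DMF, rt
Reagents that add atoms: none
Why: The Nozaki–Hiyama–Kishi reaction couples alkenyl iodides with aldehydes in the presence of free hydroxyl groups and with retention of alkene geometry, so the new carbinol carbon C2 (formed racemic) should sit cis to the C5 hydroxymethyl group.

Step 4
Reactants: 6 (Z)-2-{hydroxy[3-methoxy-4-(triisopropylsilyloxy)phenyl]methyl}but-2-ene-1,4-diol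
Product: 7 rac-{2-[3-methoxy-4-(triisopropylsilyloxy)phenyl]-2,5-dihydrofuran-3-yl}methanol
Conditions: camphorsulfonic acid (5 mol%), CH2Cl2 (high dilution), 0 °C → rt
Reagents that add atoms: none
Why: Mild acid should ionise only the benzylic and allylic C2 hydroxyl, and the cis-placed C5 hydroxyl traps the cation (SN1 etherification, cyclodehydration of a (Z)-2-ene-1,4-diol) to give the 2,5-dihydrofuran, leaving the C9 alcohol free.

Step 5
Reactants: 7 rac-{2-[3-methoxy-4-(triisopropylsilyloxy)phenyl]-2,5-dihydrofuran-3-yl}methanol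
Product: 8 {(1S,2S,5R)-2-[3-methoxy-4-(triisopropylsilyloxy)phenyl]-3,6-dioxabicyclo[3.1.0]hexan-1-yl}methanol
Conditions: Ti(OiPr)4 (20 mol%), D-(−)-diisopropyl tartrate (24 mol%), t-BuOOH (0.55 equiv), 4 Å molecular sieves, CH2Cl2, −20 °C
Reagents that add atoms: tert-butyl hydroperoxide, CC(C)(C)OO
Why: This is a Sharpless asymmetric epoxidation run as a kinetic resolution: with the D-(−)-tartrate the catalyst delivers oxygen to the C3=C4 face that is anti to the aryl group only in the (S)-enantiomer (matched case), so that half of the racemate should give the trans epoxy alcohol with C2 fixed as S, while the (R)-enantiomer, whose reagent-preferred face is blocked by the aryl group, stays behind and is removed by chromatography.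

Step 6
Reactants: 8 {(1S,2S,5R)-2-[3-methoxy-4-(triisopropylsilyloxy)phenyl]-3,6-dioxabicyclo[3.1.0]hexan-1-yl}methanol
Product: 9 (1S,2S,5R)-1-(chloromethyl)-2-[3-methoxy-4-(triisopropylsilyloxy)phenyl]-3,6-dioxabicyclo[3.1.0]hexane
Conditions: PPh3, CCl4, NaHCO3, reflux
Reagents that add atoms: carbon tetrachloride, ClC(Cl)(Cl)Cl
Why: The Appel reaction should turn the primary alcohol into the chloride under neutral conditions (SN2 on the alkoxyphosphonium ion) without opening the epoxide, with NaHCO3 scavenging traces of HCl.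

Step 7
Reactants: 10 isovanillin (3-hydroxy-4-methoxybenzaldehyde)
Product: 11 4-methoxy-3-[(triisopropylsilyl)oxy]benzaldehyde
Conditions: TIPSCl, imidazole, DMF, rt
Reagents that add atoms: triisopropylsilyl chloride (TIPSCl), CC(C)[Si](Cl)(C(C)C)C(C)C
Why: The same imidazole-promoted O-silylation as in step 1 masks the phenol before the Grignard reagent is made.

Step 8
Reactants: 11 4-methoxy-3-[(triisopropylsilyl)oxy]benzaldehyde
Product: 12 {4-methoxy-3-[(triisopropylsilyl)oxy]phenyl}methanol
Conditions: NaBH4, MeOH, 0 °C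
Reagents that add atoms: none
Why: Hydride reduction of the aldehyde by NaBH4 should give the benzylic alcohol and leave the aryl silyl ether intact.

Step 9
Reactants: 12 {4-methoxy-3-[(triisopropylsilyl)oxy]phenyl}methanol
Product: 13 4-(chloromethyl)-1-methoxy-2-[(triisopropylsilyl)oxy]benzene
Conditions: SOCl2, pyridine, CH2Cl2, 0 °C
Reagents that add atoms: thionyl chloride, O=S(Cl)Cl
Why: Thionyl chloride with pyridine converts the electron-rich benzylic alcohol into the chloride through its chlorosulfite (substitution by chloride), and the chloride is the halide that forms benzylic Grignard reagents with the least homocoupling.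

Step 10
Reactants: 13 4-(chloromethyl)-1-methoxy-2-[(triisopropylsilyl)oxy]benzene; 9 (1S,2S,5R)-1-(chloromethyl)-2-[3-methoxy-4-(triisopropylsilyloxy)phenyl]-3,6-dioxabicyclo[3.1.0]hexane
Product: 16 (3S,4S,7S)-7-{4-methoxy-3-[(triisopropylsilyl)oxy]benzyl}-4-{3-methoxy-4-[(triisopropylsilyl)oxy]phenyl}-1,5-dioxaspiro[2.4]heptane, via benzylic Grignard reagent 14 (not isolated), via chlorohydrin alkoxide 15 (not isolated)
Conditions: 13 (2.5 equiv), Mg, THF, 0 °C; then 9, CuBr·SMe2 (10 mol%), THF, −40 → −10 °C; then t-BuOK, −10 → 0 °C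
Reagents that add atoms: none
Why: Magnesium insertion turns 13 into Grignard reagent 14, whose cuprate (catalytic CuBr·SMe2) attacks the ring-fused epoxide of 9 at C4 in an SN2 opening, and the C3 alkoxide of the resulting chlorohydrin 15, made more ionic by t-BuOK, displaces chloride from the neighbouring C9. The closest known reaction type is the copper-catalysed Grignard opening of epichlorohydrin-type epoxides followed by base-induced closure of the chlorohydrin to the transposed epoxide. The only ring closed is the oxirane of the spiro-epoxide, by a 3-exo-tet Williamson etherification; the oxolane ring is carried through unchanged. C4 is set by inversion: the benzyl group must enter anti to the breaking C4–O bond, that is on the face of the C2 aryl group, which gives the 2,4-cis arrangement, while the C3–O bond is never broken, so C3 keeps the configuration set in step 5 and C2 is untouched. The step needs attack at C4 and not at C3 or C9: C3 is fully substituted, a primary alkyl chloride is inert to cuprates at this temperature, and low temperature with only catalytic copper should hold back Lewis-acid opening of the epoxide by the magnesium salts.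

Step 11
Reactants: 16 (3S,4S,7S)-7-{4-methoxy-3-[(triisopropylsilyl)oxy]benzyl}-4-{3-methoxy-4-[(triisopropylsilyl)oxy]phenyl}-1,5-dioxaspiro[2.4]heptane
Product: 17 4-[(3S,4S,7S)-7-(3-hydroxy-4-methoxybenzyl)-1,5-dioxaspiro[2.4]heptan-4-yl]-2-methoxyphenol (CNP0184956.1)
Conditions: Bu4NF, AcOH, THF, 0 °C
Reagents that add atoms: none
Why: Fluoride cleaves both aryl silyl ethers (desilylation driven by silicon–fluorine bond formation), and buffering with acetic acid keeps the phenols protonated, so the spiro-epoxide and the benzylic ether should stay intact.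

Compound list
1 | vanillin (4-hydroxy-3-methoxybenzaldehyde) | COc1cc(C=O)ccc1O | starting material
2 | 3-methoxy-4-[(triisopropylsilyl)oxy]benzaldehyde | COc1cc(C=O)ccc1O[Si](C(C)C)(C(C)C)C(C)C | intermediate
3 | but-2-yne-1,4-diol | OCC#CCO | starting material
4 | cyclic sodium alkenylaluminate from anti-hydroalumination of 3 (idealised monomeric formula, formed in the flask) | [Na+].[Na+].COCCO[Al-]1(OCCOC)OCC=C1CO[AlH-](OCCOC)OCCOC | intermediate
5 | (Z)-2-iodobut-2-ene-1,4-diol | OC/C=C(/CO)\I | intermediate
6 | (Z)-2-{hydroxy[3-methoxy-4-(triisopropylsilyloxy)phenyl]methyl}but-2-ene-1,4-diol (racemic) | OC/C=C(/CO)\C(O)c1ccc(O[Si](C(C)C)(C(C)C)C(C)C)c(OC)c1 | intermediate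
7 | rac-{2-[3-methoxy-4-(triisopropylsilyloxy)phenyl]-2,5-dihydrofuran-3-yl}methanol | OCC1=CCOC1c2ccc(O[Si](C(C)C)(C(C)C)C(C)C)c(OC)c2 | intermediate
8 | {(1S,2S,5R)-2-[3-methoxy-4-(triisopropylsilyloxy)phenyl]-3,6-dioxabicyclo[3.1.0]hexan-1-yl}methanol | C1O[C@@H](c3ccc(O[Si](C(C)C)(C(C)C)C(C)C)c(OC)c3)[C@]2(CO)O[C@H]12 | intermediate
9 | (1S,2S,5R)-1-(chloromethyl)-2-[3-methoxy-4-(triisopropylsilyloxy)phenyl]-3,6-dioxabicyclo[3.1.0]hexane | C1O[C@@H](c3ccc(O[Si](C(C)C)(C(C)C)C(C)C)c(OC)c3)[C@]2(CCl)O[C@H]12 | intermediate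
10 | isovanillin (3-hydroxy-4-methoxybenzaldehyde) | COc1ccc(C=O)cc1O | starting material
11 | 4-methoxy-3-[(triisopropylsilyl)oxy]benzaldehyde | COc1ccc(C=O)cc1O[Si](C(C)C)(C(C)C)C(C)C | intermediate
12 | {4-methoxy-3-[(triisopropylsilyl)oxy]phenyl}methanol | COc1ccc(CO)cc1O[Si](C(C)C)(C(C)C)C(C)C | intermediate
13 | 4-(chloromethyl)-1-methoxy-2-[(triisopropylsilyl)oxy]benzene | COc1ccc(CCl)cc1O[Si](C(C)C)(C(C)C)C(C)C | intermediate
14 | {4-methoxy-3-[(triisopropylsilyl)oxy]benzyl}magnesium chloride (formed in the flask) | COc1ccc(C[Mg]Cl)cc1O[Si](C(C)C)(C(C)C)C(C)C | intermediate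
15 | (2S,3R,4S)-3-(chloromethyl)-4-{4-methoxy-3-[(triisopropylsilyl)oxy]benzyl}-2-{3-methoxy-4-[(triisopropylsilyl)oxy]phenyl}oxolan-3-ol (present in the flask as its alkoxide) | COc1ccc(C[C@H]2CO[C@@H](c3ccc(O[Si](C(C)C)(C(C)C)C(C)C)c(OC)c3)[C@@]2(O)CCl)cc1O[Si](C(C)C)(C(C)C)C(C)C | intermediate
16 | (3S,4S,7S)-7-{4-methoxy-3-[(triisopropylsilyl)oxy]benzyl}-4-{3-methoxy-4-[(triisopropylsilyl)oxy]phenyl}-1,5-dioxaspiro[2.4]heptane | COc1ccc(C[C@H]2CO[C@@H](c3ccc(O[Si](C(C)C)(C(C)C)C(C)C)c(OC)c3)[C@@]23CO3)cc1O[Si](C(C)C)(C(C)C)C(C)C | intermediate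
17 | 4-[(3S,4S,7S)-7-(3-hydroxy-4-methoxybenzyl)-1,5-dioxaspiro[2.4]heptan-4-yl]-2-methoxyphenol (CNP0184956.1) | COc1ccc(C[C@H]2CO[C@@H](c3ccc(O)c(OC)c3)[C@@]23CO3)cc1O | target

Total step count: 11. Longest linear sequence: 7 steps (steps 1, 3, 4, 5, 6, 10, 11 from vanillin; the same length through step 2 from but-2-yne-1,4-diol).

Steps most likely to fail

Step 10. The chemoselectivity may be lost: the magnesium salts may open or rearrange the fully substituted epoxide carbon before the cuprate reaches C4, or ring closure of the chlorohydrin alkoxide may stay incomplete or go astray. The fallback separates carbon–carbon bond formation from construction of the spiro-epoxide and sets out from 8. Excess Grignard reagent 14 with CuBr·SMe2 in THF at −40 °C should open the epoxy alcohol, as its magnesium alkoxide and with no leaving group on C9, at C4 with the same inversion. This gives the diol (2S,3S,4S)-3-(hydroxymethyl)-4-{4-methoxy-3-[(triisopropylsilyl)oxy]benzyl}-2-{3-methoxy-4-[(triisopropylsilyl)oxy]phenyl}oxolan-3-ol F1. TsCl, Et3N and catalytic DMAP in CH2Cl2 at 0 °C should sulfonylate only the primary hydroxyl, giving the monotosylate {(2S,3S,4S)-3-hydroxy-4-{4-methoxy-3-[(triisopropylsilyl)oxy]benzyl}-2-{3-methoxy-4-[(triisopropylsilyl)oxy]phenyl}oxolan-3-yl}methyl 4-methylbenzenesulfonate F2. NaH in THF at 0 °C then closes the oxirane, and the route is rejoined at 16.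

Step 5. The rate difference between the two enantiomers of 7 may be too small, so that the epoxy alcohol is obtained with insufficient enantiomeric purity or mixed with the cis-epoxide of the mismatched enantiomer. The fallback replaces the kinetic resolution by a physical one and sets out from 7. Preparative chromatography on a chiral stationary phase gives {(2S)-2-[3-methoxy-4-(triisopropylsilyloxy)phenyl]-2,5-dihydrofuran-3-yl}methanol F3. This single enantiomer is then epoxidised in the matched sense with Ti(OiPr)4, D-(−)-diisopropyl tartrate and excess t-BuOOH to full conversion, where catalyst and substrate both direct oxygen anti to the aryl group, and the route is rejoined at 8.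

Step 3. The alkenylchromium intermediate may be lost by protonolysis or by β-elimination of the neighbouring hydroxyl, so that reduction of the carbon–iodine bond outruns addition to the aldehyde. The fallback uses a protected alkenyllithium and sets out from 5. TBSCl and imidazole give (Z)-1,4-bis[(tert-butyldimethylsilyl)oxy]-2-iodobut-2-ene F4. Iodine–lithium exchange with t-BuLi in Et2O at −78 °C and addition of 2 should give racemic (Z)-4-[(tert-butyldimethylsilyl)oxy]-2-{[(tert-butyldimethylsilyl)oxy]methyl}-1-[3-methoxy-4-(triisopropylsilyloxy)phenyl]but-2-en-1-ol F5. AcOH–THF–water at rt removes the two alkyl silyl ethers while the aryl silyl ether stays, and the route is rejoined at 6.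

Further compounds
F1 | step 10 | (2S,3S,4S)-3-(hydroxymethyl)-4-{4-methoxy-3-[(triisopropylsilyl)oxy]benzyl}-2-{3-methoxy-4-[(triisopropylsilyl)oxy]phenyl}oxolan-3-ol | COc1ccc(C[C@H]2CO[C@@H](c3ccc(O[Si](C(C)C)(C(C)C)C(C)C)c(OC)c3)[C@@]2(O)CO)cc1O[Si](C(C)C)(C(C)C)C(C)C
F2 | step 10 | {(2S,3S,4S)-3-hydroxy-4-{4-methoxy-3-[(triisopropylsilyl)oxy]benzyl}-2-{3-methoxy-4-[(triisopropylsilyl)oxy]phenyl}oxolan-3-yl}methyl 4-methylbenzenesulfonate | COc1ccc(C[C@H]2CO[C@@H](c3ccc(O[Si](C(C)C)(C(C)C)C(C)C)c(OC)c3)[C@@]2(O)COS(=O)(=O)c4ccc(C)cc4)cc1O[Si](C(C)C)(C(C)C)C(C)C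
F3 | step 5 | {(2S)-2-[3-methoxy-4-(triisopropylsilyloxy)phenyl]-2,5-dihydrofuran-3-yl}methanol | OCC1=CCO[C@H]1c2ccc(O[Si](C(C)C)(C(C)C)C(C)C)c(OC)c2
F4 | step 3 | (Z)-1,4-bis[(tert-butyldimethylsilyl)oxy]-2-iodobut-2-ene | CC(C)(C)[Si](C)(C)OC/C=C(/CO[Si](C)(C)C(C)(C)C)\I
F5 | step 3 | (Z)-4-[(tert-butyldimethylsilyl)oxy]-2-{[(tert-butyldimethylsilyl)oxy]methyl}-1-[3-methoxy-4-(triisopropylsilyloxy)phenyl]but-2-en-1-ol (racemic) | CC(C)(C)[Si](C)(C)OC/C=C(/CO[Si](C)(C)C(C)(C)C)\C(O)c1ccc(O[Si](C(C)C)(C(C)C)C(C)C)c(OC)c1
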